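**Retrosynthetic overview**

1. Numbering: chromane numbering is used; ring A is the benzene ring (C4a, C5, C6, C7, C8, C8a) and ring B is the pyran ring (O1, C2, C3, C4, C4a, C8a).
2. Target 23 ⇐ 22 (fluoride release of the acid) ⇐ 20 (Heck dienylation of the C2 vinyl group) ⇐ 17 (dehydrogenation; ring A is aromatized late).
3. Key disconnection O1–C8a: the tertiary C2 hydroxyl condenses on the C8a carbonyl of a cyclohexane-1,3-dione that is built in the same flask from three components, β-ketophosphonate 9, acetaldehyde 13 and malonate 12 (C7=C8 olefination, C6–C7 Michael addition, C4a–C5 Claisen closure). Ring A forms first at the dihydro level, ring B second.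
4. Enabling feature: the two meta oxygens of ring A (O1 on C8a, OH on C5, both flanking C4a) with the carboxyl on C6 next to C5. Ring A is therefore a masked 4-alkoxycarbonylcyclohexane-1,3-dione in which C8a is a carbonyl carbon five atoms away from the C2 oxygen, so ring B can close as a six-membered vinylogous ester.
5. 9 ⇐ (R)-lactone 5 + lithiated phosphonate 8; 5 ⇐ (R)-linalool 1, which supplies the C2 stereocentre with its methyl and vinyl groups and C3, C4 and C4a.

Key step: step 7

Assumption: (R)-(−)-linalool is used at high enantiomeric purity; its carbinol carbon becomes C2, and no step of the route breaks the C2–O bond.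

**Route**

Step 1
Reactants: 1 (R)-(−)-linalool [(3R)-3,7-dimethylocta-1,6-dien-3-ol]
Product: 3 (5R)-5-ethenyl-5-methyloxolan-2-ol (anomer mixture; lactol of the γ-hydroxy aldehyde), via secondary ozonide 2 (not isolated)
Conditions: O3 (1.0 equiv, indicator dye end point), CH2Cl2, −78 °C; then Me2S, −78 °C → rt
Reagents that add atoms: ozone, [O-][O+]=O
Why: Ozonolysis with reductive work-up should cleave only the electron-rich trisubstituted alkene, which reacts far faster than the vinyl group, and the resulting γ-hydroxy aldehyde closes to the lactol without touching the carbinol stereocentre (the future C2).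

Step 2
Reactants: 3 (5R)-5-ethenyl-5-methyloxolan-2-ol
Product: 4 (3R)-3-methylhept-1-en-6-yn-3-ol
Conditions: dimethyl (1-diazo-2-oxopropyl)phosphonate, K2CO3, MeOH, 0 °C → rt
Reagents that add atoms: dimethyl (1-diazo-2-oxopropyl)phosphonate, CC(=O)C(=[N+]=[N-])P(=O)(OC)OC
Why: Ohira–Bestmann (Seyferth–Gilbert) homologation should convert the open hydroxy aldehyde form of the lactol into the terminal alkyne under mild carbonate conditions that leave the tertiary allylic alcohol alone.

Step 3
Reactants: 4 (3R)-3-methylhept-1-en-6-yn-3-ol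
Product: 5 (6R)-6-ethenyl-6-methyloxan-2-one
Conditions: CpRuCl[P(C6H4-4-OMe)3]2 (5 mol %), P(C6H4-4-OMe)3, N-hydroxysuccinimide, Bu4NBr, NaHCO3, DMF/H2O, 85 °C
Reagents that add atoms: N-hydroxysuccinimide, O=C1CCC(=O)N1O
Why: Ruthenium-catalysed oxidative cyclization of a bis-homopropargylic alcohol: the terminal alkyne forms a ruthenium vinylidene, the hydroxyl adds to its α-carbon to give a six-membered oxacarbene, and N-hydroxysuccinimide transfers oxygen to release the δ-lactone with the carbinol C–O bond intact.

Step 4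
Reactants: 6 5-bromo-2-methylpent-2-ene; 7 triethyl phosphite
Product: 8 diethyl (4-methylpent-3-en-1-yl)phosphonate
Conditions: neat, 150 °C, EtBr distilled off
Reagents that add atoms: none
Why: Michaelis–Arbuzov reaction of an unhindered primary bromide, driven by loss of volatile bromoethane.

Step 5
Reactants: 5 (6R)-6-ethenyl-6-methyloxan-2-one; 8 diethyl (4-methylpent-3-en-1-yl)phosphonate
Product: 9 diethyl [(10R)-10-hydroxy-2,10-dimethyl-6-oxododeca-2,11-dien-5-yl]phosphonate (C5 epimers; in equilibrium with its cyclic hemiketal)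
Conditions: 8 (2.2 equiv), n-BuLi (2.2 equiv), THF, −78 °C; then 5, −78 → −20 °C; aq. NH4Cl
Reagents that add atoms: none
Why: Claisen-type acylation of an α-lithioalkylphosphonate by a lactone; the second equivalent of carbanion deprotonates the β-ketophosphonate as it forms and so prevents over-addition, and acyl–oxygen cleavage leaves the tertiary alcohol configuration untouched.

Step 6
Reactants: 10 malonic acid; 11 2-(trimethylsilyl)ethanol
Product: 12 bis[2-(trimethylsilyl)ethyl] malonate
Conditions: 11 (2.2 equiv in all), DCC (2.2 equiv), DMAP (5 mol %), MeCN/CH2Cl2, 0 °C → rt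
Reagents that add atoms: 2-(trimethylsilyl)ethanol (second equivalent of 11), C[Si](C)(C)CCO
Why: Twofold Steglich-type carbodiimide esterification, in which each carboxyl group of malonic acid takes up one molecule of the alcohol, should give the fluoride-cleavable diester, chosen so that the final hindered acid can be released without hydrolysis.

Step 7
Reactants: 9 diethyl [(10R)-10-hydroxy-2,10-dimethyl-6-oxododeca-2,11-dien-5-yl]phosphonate; 12 bis[2-(trimethylsilyl)ethyl] malonate; 13 acetaldehyde
Product: 17 2-(trimethylsilyl)ethyl (2R)-2-ethenyl-2,7-dimethyl-8-(3-methylbut-2-en-1-yl)-5-oxo-3,4,5,6,7,8-hexahydro-2H-chromene-6-carboxylate (mixture of C6/C7/C8 diastereomers), via enone 14 (not isolated), via Michael adduct 15 (not isolated), via hydroxy dione 16 (not isolated)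
Conditions: KOtBu (1.05 equiv), THF, 0 °C, then MeCHO (1.3 equiv), 0 °C → rt, excess MeCHO purged; then 12 (1.5 equiv), KOtBu (2.2 equiv), t-BuOH/THF, 65 °C; then AcOH (to pH 5), PPTS (10 mol %), 4 Å MS, toluene, 45 °C
Reagents that add atoms: none
Why: Mechanism: the potassium enolate of 9 olefinates acetaldehyde (Horner–Wadsworth–Emmons) to enone 14 of either geometry, the anion of malonate 12 adds to its methyl-bearing β-carbon (Michael, C6–C7) to give 15, and the C4a enolate of this ketone closes ring A by 6-exo-trig Claisen (Dieckmann-type) acylation on one malonate ester (C4a–C5), the stabilized dione enolate of 16 pulling both equilibria forward. After buffering with acid the tertiary C2 hydroxyl adds to the C8a carbonyl (6-exo-trig hemiketal formation) and water is lost to give the vinylogous ester, which makes the O1–C8a bond and closes ring B. The closest known reaction types are the malonate/enone Michael–Claisen synthesis of 4-alkoxycarbonylcyclohexane-1,3-diones and the acid-catalysed cyclodehydration of 2-(3-hydroxyalkyl)cyclohexane-1,3-diones to hexahydrochromen-5-ones, here run in one flask after the olefination. The new sp3 centres C6, C7 and C8 form without control and need none because step 8 flattens all three, so every diastereomer and both enone isomers funnel to one arene, while C2 keeps its configuration because O1 acts as the nucleophile and the C2–O bond is never broken. The step needs condensation at C8a and not at C5: the C6 ester holds the C5 oxygen in the chelated β-keto ester enol and leaves C8a as the ketone-like carbon, which is where amines and alcohols are known to condense in this class of ester-bearing diones, and since the closure is reversible it should settle on the isomer that keeps the C5 carbonyl conjugated to the ester. It also needs the tertiary allylic alcohol not to ionize, which the weak acid (PPTS, 45 °C) and the vinyl (not yet dienyl) substituent at C2 should secure.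

Step 8
Reactants: 17 2-(trimethylsilyl)ethyl (2R)-2-ethenyl-2,7-dimethyl-8-(3-methylbut-2-en-1-yl)-5-oxo-3,4,5,6,7,8-hexahydro-2H-chromene-6-carboxylate
Product: 20 2-(trimethylsilyl)ethyl (2R)-2-ethenyl-5-hydroxy-2,7-dimethyl-8-(3-methylbut-2-en-1-yl)-3,4-dihydro-2H-chromene-6-carboxylate, via sulfilimine 18 (not isolated), via cyclohexadienone 19 (not isolated)
Conditions: LiN(SiMe3)2 (1.2 equiv), THF, −78 °C; then N-tert-butylbenzenesulfinimidoyl chloride (1.3 equiv), −78 °C → rt
Reagents that add atoms: none
Why: Mukaiyama dehydrogenation: the C6 enolate of the β-keto ester attacks sulfur, syn-elimination toward the only β-hydrogen (C7–H) gives dienone 19, and this tautomerizes at once (C8–H to oxygen) to the phenol, erasing the C6/C7/C8 stereocentres under conditions that spare the prenyl and vinyl groups and the benzylic C4.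

Step 9
Reactants: 20 2-(trimethylsilyl)ethyl (2R)-2-ethenyl-5-hydroxy-2,7-dimethyl-8-(3-methylbut-2-en-1-yl)-3,4-dihydro-2H-chromene-6-carboxylate; 21 1-bromo-2-methylprop-1-ene
Product: 22 2-(trimethylsilyl)ethyl (2R)-5-hydroxy-2,7-dimethyl-8-(3-methylbut-2-en-1-yl)-2-[(1E)-4-methylpenta-1,3-dien-1-yl]-3,4-dihydro-2H-chromene-6-carboxylate
Conditions: Pd(OAc)2 (10 mol %), Bu4NCl, NaHCO3, DMF, 60 °C (sealed tube)
Reagents that add atoms: none
Why: Mizoroki–Heck reaction under Jeffery conditions: the alkenylpalladium bromide should add to the free terminus of the monosubstituted vinyl group, and syn β-hydride elimination, possible only toward the new substituent because C2 is quaternary, should give the E-diene while the trisubstituted prenyl alkene does not insert.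

Step 10
Reactants: 22 2-(trimethylsilyl)ethyl (2R)-5-hydroxy-2,7-dimethyl-8-(3-methylbut-2-en-1-yl)-2-[(1E)-4-methylpenta-1,3-dien-1-yl]-3,4-dihydro-2H-chromene-6-carboxylate
Product: 23 (2R)-5-hydroxy-2,7-dimethyl-8-(3-methylbut-2-en-1-yl)-2-[(1E)-4-methylpenta-1,3-dien-1-yl]-3,4-dihydro-2H-chromene-6-carboxylic acid (target)
Conditions: Bu4NF (3 equiv), THF, 0 °C → rt; cold dilute HCl to pH 3–4
Reagents that add atoms: none
Why: Fluoride-induced fragmentation of the 2-(trimethylsilyl)ethyl ester (attack at silicon, β-elimination) should release the carboxylate without heat or hydrolysis and with only a brief cold acidification, so the tertiary dienylic aryl ether, the C2 configuration and the easily decarboxylated β-resorcylic acid survive.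

**Compound list**

1 | (R)-(−)-linalool, (3R)-3,7-dimethylocta-1,6-dien-3-ol | C=C[C@@](O)(C)CCC=C(C)C | starting material
2 | (3R)-5-(5,5-dimethyl-1,2,4-trioxolan-3-yl)-3-methylpent-1-en-3-ol (secondary ozonide) | C=C[C@@](O)(C)CCC1OOC(C)(C)O1 | intermediate
3 | (5R)-5-ethenyl-5-methyloxolan-2-ol (anomer mixture) | C=C[C@@]1(C)CCC(O)O1 | intermediate
4 | (3R)-3-methylhept-1-en-6-yn-3-ol | C=C[C@@](O)(C)CCC#C | intermediate
5 | (6R)-6-ethenyl-6-methyloxan-2-one | C=C[C@@]1(C)CCCC(=O)O1 | intermediate
6 | 5-bromo-2-methylpent-2-ene | CC(C)=CCCBr | starting material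
7 | triethyl phosphite | CCOP(OCC)OCC | starting material
8 | diethyl (4-methylpent-3-en-1-yl)phosphonate | CCOP(=O)(CCC=C(C)C)OCC | intermediate
9 | diethyl [(10R)-10-hydroxy-2,10-dimethyl-6-oxododeca-2,11-dien-5-yl]phosphonate (C5 epimers) | C=C[C@@](O)(C)CCCC(=O)C(CC=C(C)C)P(=O)(OCC)OCC | intermediate
10 | malonic acid | OC(=O)CC(=O)O | starting material
11 | 2-(trimethylsilyl)ethanol | C[Si](C)(C)CCO | starting material
12 | bis[2-(trimethylsilyl)ethyl] malonate | C[Si](C)(C)CCOC(=O)CC(=O)OCC[Si](C)(C)C | intermediate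
13 | acetaldehyde | CC=O | starting material
14 | (10R)-5-ethylidene-10-hydroxy-2,10-dimethyldodeca-2,11-dien-6-one (E/Z mixture) | C=C[C@@](O)(C)CCCC(=O)C(CC=C(C)C)=CC | intermediate
15 | bis[2-(trimethylsilyl)ethyl] 2-[(8R)-8-hydroxy-8-methyl-3-(3-methylbut-2-en-1-yl)-4-oxodec-9-en-2-yl]malonate (diastereomer mixture) | C=C[C@@](O)(C)CCCC(=O)C(CC=C(C)C)C(C)C(C(=O)OCC[Si](C)(C)C)C(=O)OCC[Si](C)(C)C | intermediate
16 | 2-(trimethylsilyl)ethyl 3-[(3R)-3-hydroxy-3-methylpent-4-en-1-yl]-6-methyl-5-(3-methylbut-2-en-1-yl)-2,4-dioxocyclohexane-1-carboxylate (diastereomer and tautomer mixture) | C=C[C@@](O)(C)CCC1C(=O)C(C(=O)OCC[Si](C)(C)C)C(C)C(CC=C(C)C)C1=O | intermediate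
17 | 2-(trimethylsilyl)ethyl (2R)-2-ethenyl-2,7-dimethyl-8-(3-methylbut-2-en-1-yl)-5-oxo-3,4,5,6,7,8-hexahydro-2H-chromene-6-carboxylate (C6/C7/C8 diastereomers) | C=C[C@@]1(C)CCC2=C(O1)C(CC=C(C)C)C(C)C(C(=O)OCC[Si](C)(C)C)C2=O | intermediate
18 | C6 S-phenyl-N-tert-butylsulfilimine adduct of 17 | C=C[C@@]1(C)CCC2=C(O1)C(CC=C(C)C)C(C)C(C(=O)OCC[Si](C)(C)C)(S(=NC(C)(C)C)c3ccccc3)C2=O | intermediate
19 | 2-(trimethylsilyl)ethyl (2R)-2-ethenyl-2,7-dimethyl-8-(3-methylbut-2-en-1-yl)-5-oxo-3,4,5,8-tetrahydro-2H-chromene-6-carboxylate (keto tautomer of 20) | C=C[C@@]1(C)CCC2=C(O1)C(CC=C(C)C)C(C)=C(C(=O)OCC[Si](C)(C)C)C2=O | intermediate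
20 | 2-(trimethylsilyl)ethyl (2R)-2-ethenyl-5-hydroxy-2,7-dimethyl-8-(3-methylbut-2-en-1-yl)-3,4-dihydro-2H-chromene-6-carboxylate | C=C[C@@]1(C)CCc2c(O)c(C(=O)OCC[Si](C)(C)C)c(C)c(CC=C(C)C)c2O1 | intermediate
21 | 1-bromo-2-methylprop-1-ene | CC(C)=CBr | starting material
22 | 2-(trimethylsilyl)ethyl (2R)-5-hydroxy-2,7-dimethyl-8-(3-methylbut-2-en-1-yl)-2-[(1E)-4-methylpenta-1,3-dien-1-yl]-3,4-dihydro-2H-chromene-6-carboxylate | CC(C)=C/C=C/[C@@]1(C)CCc2c(O)c(C(=O)OCC[Si](C)(C)C)c(C)c(CC=C(C)C)c2O1 | intermediate
23 | (2R)-5-hydroxy-2,7-dimethyl-8-(3-methylbut-2-en-1-yl)-2-[(1E)-4-methylpenta-1,3-dien-1-yl]-3,4-dihydro-2H-chromene-6-carboxylic acid | CC(C)=C/C=C/[C@@]1(C)CCc2c(O)c(C(=O)O)c(C)c(CC=C(C)C)c2O1 | target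

**Step count and risks**

Total step count: 10. Longest linear sequence: 8 steps (1, 2, 3, 5, 7, 8, 9, 10); steps 4 and 6 are side branches.

Steps most likely to fail:

Step 7. What may go wrong: condensation of the hydroxyl at C5 instead of C8a, ionization of the tertiary allylic alcohol in the acid stage (loss of enantiopurity, closure through the C2–O bond), or stalling of the Michael addition on the α,β-disubstituted enone. Fallback, setting out from 16 (isolated after the acetic acid quench, with the PPTS stage left out): ring A would be dehydrogenated first (excess LiN(SiMe3)2, then N-tert-butylbenzenesulfinimidoyl chloride, as in step 8) to the resorcylate 2-(trimethylsilyl)ethyl 2,4-dihydroxy-3-[(3R)-3-hydroxy-3-methylpent-4-en-1-yl]-6-methyl-5-(3-methylbut-2-en-1-yl)benzoate F1. The hydroxyl para to the ester, the only phenol not chelated to the ester carbonyl, would be sulfonylated with PhNTf2/K2CO3 to the aryl triflate 2-(trimethylsilyl)ethyl 2-hydroxy-3-[(3R)-3-hydroxy-3-methylpent-4-en-1-yl]-6-methyl-5-(3-methylbut-2-en-1-yl)-4-[(trifluoromethanesulfonyl)oxy]benzoate F2. The O1–C8a bond would then be closed by palladium-catalysed intramolecular C–O coupling of the tertiary alcohol (Pd(OAc)2, 2-(di-tert-butylphosphino)-1,1'-binaphthyl, Cs2CO3, toluene, 80 °C), which has no regiochemical choice and no acid, and the route is rejoined at 20.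

Step 9. What may go wrong: β-aryloxy elimination from the alkylpalladium intermediate (opening of ring B) competing with β-hydride elimination, or slow insertion next to the quaternary C2. Fallback, setting out from 20: cross-metathesis with 2-ethenyl-4,4,5,5-tetramethyl-1,3,2-dioxaborolane (second-generation Hoveyda–Grubbs catalyst, toluene, 60 °C) would give the E-alkenylboronate 2-(trimethylsilyl)ethyl (2R)-5-hydroxy-2,7-dimethyl-8-(3-methylbut-2-en-1-yl)-2-[(E)-2-(4,4,5,5-tetramethyl-1,3,2-dioxaborolan-2-yl)ethenyl]-3,4-dihydro-2H-chromene-6-carboxylate F3. Suzuki–Miyaura coupling of F3 with 21 (Pd(PPh3)4, K3PO4, THF/H2O, 50 °C), in which palladium never sits on an sp3 carbon next to O1, would rejoin the route at 22.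

Step 3. What may go wrong: competing enyne pathways of the ruthenium catalyst (4 is a 1,6-enyne) or solvolysis of the tertiary allylic lactone in hot aqueous DMF. Fallback, setting out from 3: Wittig olefination with (methoxymethyl)triphenylphosphonium chloride/KOtBu (THF, 0 °C) would give the enol ether (3R)-7-methoxy-3-methylhepta-1,6-dien-3-ol F4. PPTS in wet acetone at rt would hydrolyse it, the δ-hydroxy aldehyde closing to the lactol (6R)-6-ethenyl-6-methyloxan-2-ol F5. Oxidation with TEMPO/PhI(OAc)2 (CH2Cl2, rt) would rejoin the route at 5.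

Further compounds
F1 | step 7 | 2-(trimethylsilyl)ethyl 2,4-dihydroxy-3-[(3R)-3-hydroxy-3-methylpent-4-en-1-yl]-6-methyl-5-(3-methylbut-2-en-1-yl)benzoate | C=C[C@@](O)(C)CCc1c(O)c(C(=O)OCC[Si](C)(C)C)c(C)c(CC=C(C)C)c1O
F2 | step 7 | 2-(trimethylsilyl)ethyl 2-hydroxy-3-[(3R)-3-hydroxy-3-methylpent-4-en-1-yl]-6-methyl-5-(3-methylbut-2-en-1-yl)-4-[(trifluoromethanesulfonyl)oxy]benzoate | C=C[C@@](O)(C)CCc1c(O)c(C(=O)OCC[Si](C)(C)C)c(C)c(CC=C(C)C)c1OS(=O)(=O)C(F)(F)F
F3 | step 9 | 2-(trimethylsilyl)ethyl (2R)-5-hydroxy-2,7-dimethyl-8-(3-methylbut-2-en-1-yl)-2-[(E)-2-(4,4,5,5-tetramethyl-1,3,2-dioxaborolan-2-yl)ethenyl]-3,4-dihydro-2H-chromene-6-carboxylate | CC1(C)OB(/C=C/[C@@]2(C)CCc3c(O)c(C(=O)OCC[Si](C)(C)C)c(C)c(CC=C(C)C)c3O2)OC1(C)C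
F4 | step 3 | (3R)-7-methoxy-3-methylhepta-1,6-dien-3-ol (E/Z mixture) | C=C[C@@](O)(C)CCC=COC
F5 | step 3 | (6R)-6-ethenyl-6-methyloxan-2-ol (anomer mixture) | C=C[C@@]1(C)CCCC(O)O1
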